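## Retrosynthetic overview

1. Locants follow 2H-chromene numbering. Ring A is the dihydropyran (O1, C2, C3, C4, C4a, C8a) and ring B the carbocycle (C4a, C5, C6, C7, C8, C8a).
2. Enabling feature: ring B is a 2,2-dialkyl-1,3-dione (C5=O, quaternary C6, C7=O). C5 is also the acyl carbon of the enolised β-triketone C4(OH)=C4a–C5=O, so C4a–C5 and C6–C7 are both C-acylation (Claisen) bonds of opposite sense. Because C2′ of the prenyl group is γ to C5, C5 can be held as a γ-lactone carbonyl.
3. Key disconnection (ring B, closed last): a γ-butyrolactone and a glutaric anhydride. The lactone carries C5, C6, the cyclobutylmethyl group and the prenyl group stored as a lactonised Horner–Wittig adduct; this temporary ring fixes the enolate geometry and directs the C6 configuration. The anhydride carries ring A, C7, C8 and the side chain; this temporary ring releases a vinylketene at C7 and the free side-chain carboxylate. One anionic cascade forms C6–C7 and C4a–C5, opens both temporary rings and unveils the prenyl group, so the acid needs no protecting group.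
4. Lactone fragment: CBS reduction of a β-keto phosphine oxide, then alkylation with a cyclobutylmethyl triflate made from (−)-verbenone. Anhydride fragment: Evans syn aldol, acetoacetate dianion acylation and cyclodehydration build ring A; an iminium-catalysed Michael addition to cinnamaldehyde sets the benzylic centre.
5. Order of ring formation: cyclobutane (chiral pool), temporary lactone (step 6), ring A (step 12), temporary anhydride (step 15), ring B (step 16).

Key step: step 16

Remark: the target is handled as the drawn enol tautomer of its cyclic β,β′-triketone, and centres that are planarised later are carried as epimer mixtures.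

## Route

Step 1
Reactants: 1 (1S,5S)-4,6,6-trimethylbicyclo[3.1.1]hept-3-en-2-one [(−)-verbenone]
Product: 2 (1S,3R)-3-acetyl-2,2-dimethylcyclobutane-1-carboxylic acid
Conditions: RuCl3 hydrate (2 mol%), NaIO4 (4.5 equiv), CCl4/MeCN/H2O, rt
Reagents that add atoms: NaIO4 [Na+].[O-]I(=O)(=O)=O; water O
Why: Oxidative cleavage of the enone C=C by RuO4 formed in situ, with loss of the former C3 as CO2 from the intermediate α-keto acid, is the established degradation of verbenone to cis-pinononic acid and carries both cyclobutane centres over from the chiral pool.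

Step 2
Reactants: 2 (1S,3R)-3-acetyl-2,2-dimethylcyclobutane-1-carboxylic acid
Product: 3 (1S,3S)-2,2-dimethyl-3-(prop-1-en-2-yl)cyclobutane-1-carboxylic acid
Conditions: Ph3PCH3Br (2.6 equiv), KOtBu (2.5 equiv), THF, 0 °C to rt; then aq. HCl
Reagents that add atoms: methyltriphenylphosphonium bromide C[P+](c1ccccc1)(c1ccccc1)c1ccccc1.[Br-]
Why: Wittig methylenation of the methyl ketone, with the acid carried as its potassium carboxylate, should give the isopropenyl group, the ylide being used cold and in small excess so that the ketone α-centre does not epimerise to the trans series.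

Step 3
Reactants: 3 (1S,3S)-2,2-dimethyl-3-(prop-1-en-2-yl)cyclobutane-1-carboxylic acid
Product: 4 [(1S,3S)-2,2-dimethyl-3-(prop-1-en-2-yl)cyclobutyl]methanol
Conditions: LiAlH4, THF, 0 °C to reflux; aq. NaOH work-up
Reagents that add atoms: none
Why: LiAlH4 reduction of the carboxylic acid to the primary alcohol leaves the unactivated 1,1-disubstituted alkene and both stereocentres untouched.

Step 4
Reactants: 4 [(1S,3S)-2,2-dimethyl-3-(prop-1-en-2-yl)cyclobutyl]methanol
Product: 5 [(1S,3S)-2,2-dimethyl-3-(prop-1-en-2-yl)cyclobutyl]methyl trifluoromethanesulfonate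
Conditions: Tf2O, pyridine, CH2Cl2, −78 to −30 °C; used crude at once
Reagents that add atoms: trifluoromethanesulfonic anhydride O=S(=O)(OS(=O)(=O)C(F)(F)F)C(F)(F)F
Why: Sulfonylation of the primary alcohol gives the triflate needed for an SN2 alkylation at this β-branched carbon, and cold, non-polar handling should keep it from ionising to the rearrangement-prone cyclobutylcarbinyl cation.

Step 5
Reactants: 6 diphenyl(propan-2-yl)phosphane oxide; 7 methyl 4-chloro-4-oxobutanoate
Product: 8 methyl 5-(diphenylphosphoryl)-5-methyl-4-oxohexanoate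
Conditions: 6, n-BuLi, THF, −78 °C; then cannulated into 7, THF, −78 °C
Reagents that add atoms: none
Why: Acylation of the α-lithiated alkyldiphenylphosphine oxide by the acid chloride (first half of a Horner–Wittig sequence) should stop at the β-keto phosphine oxide because the chloride is far more reactive than the methyl ester and the carbanion is added to the electrophile.

Step 6
Reactants: 8 methyl 5-(diphenylphosphoryl)-5-methyl-4-oxohexanoate
Product: 10 (5S)-5-[2-(diphenylphosphoryl)propan-2-yl]oxolan-2-one, via hydroxy ester 9 (not isolated)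
Conditions: (R)-2-methyl-CBS-oxazaborolidine (15 mol%), BH3·SMe2, THF, −20 °C; MeOH; then TsOH (cat.), toluene, 50 °C
Reagents that add atoms: none
Why: Corey–Bakshi–Shibata reduction should distinguish the quaternary phosphoryl-bearing carbon (large) from the CH2 chain (small), so that the (R)-oxazaborolidine gives the (S)-carbinol, which lactonises under acid catalysis and can be recrystallised to raise the ee.

Step 7
Reactants: 10 (5S)-5-[2-(diphenylphosphoryl)propan-2-yl]oxolan-2-one; 5 [(1S,3S)-2,2-dimethyl-3-(prop-1-en-2-yl)cyclobutyl]methyl trifluoromethanesulfonate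
Product: 11 (5S)-3-{[(1R,3S)-2,2-dimethyl-3-(prop-1-en-2-yl)cyclobutyl]methyl}-5-[2-(diphenylphosphoryl)propan-2-yl]oxolan-2-one (C3 epimers)
Conditions: LiN(iPr)2, THF, −78 °C; then 5, DMPU, −78 to −30 °C
Reagents that add atoms: none
Why: SN2 alkylation of the lithium enolate of the γ-butyrolactone by the primary triflate should install the cyclobutylmethyl group at C3, mainly trans to the C5 substituent, a centre that is planarised again in step 16.

Step 8
Reactants: 12 (4S)-4-benzyl-3-propanoyl-1,3-oxazolidin-2-one; 13 acetaldehyde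
Product: 14 (4S)-4-benzyl-3-[(2S,3R)-3-hydroxy-2-methylbutanoyl]-1,3-oxazolidin-2-one
Conditions: Bu2BOTf, iPr2NEt, CH2Cl2, −78 to 0 °C; then pH 7 buffer, MeOH, H2O2
Reagents that add atoms: none
Why: The Evans syn aldol reaction through the Z-boron enolate and a closed chair transition state should set both new centres (2S,3R) under control of the (S)-benzyl auxiliary.

Step 9
Reactants: 14 (4S)-4-benzyl-3-[(2S,3R)-3-hydroxy-2-methylbutanoyl]-1,3-oxazolidin-2-one
Product: 15 (2S,3R)-3-hydroxy-N-methoxy-N,2-dimethylbutanamide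
Conditions: MeNHOMe·HCl, AlMe3, CH2Cl2, −20 °C to rt
Reagents that add atoms: N,O-dimethylhydroxylamine hydrochloride CNOC.Cl
Why: Aluminium amide transamination cleaves the imide at the exocyclic carbonyl to give the Weinreb amide and releases the auxiliary without touching the two stereocentres.

Step 10
Reactants: 15 (2S,3R)-3-hydroxy-N-methoxy-N,2-dimethylbutanamide
Product: 16 (2S,3R)-3-[(tert-butyldimethylsilyl)oxy]-N-methoxy-N,2-dimethylbutanamide
Conditions: TBSCl, imidazole, DMF, rt
Reagents that add atoms: tert-butyl(chloro)dimethylsilane CC(C)(C)[Si](C)(C)Cl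
Why: Silylation of the secondary alcohol protects it against retro-aldol cleavage and alkoxide formation in the following Claisen-type step.

Step 11
Reactants: 16 (2S,3R)-3-[(tert-butyldimethylsilyl)oxy]-N-methoxy-N,2-dimethylbutanamide; 17 tert-butyl 3-oxobutanoate
Product: 18 tert-butyl (6S,7R)-7-[(tert-butyldimethylsilyl)oxy]-6-methyl-3,5-dioxooctanoate
Conditions: 17, NaH then n-BuLi, THF, 0 °C; then 16, −78 to 0 °C; aq. NH4Cl
Reagents that add atoms: none
Why: The acetoacetate dianion reacts at its terminal carbon with the Weinreb amide (Claisen-type acylation held at the ketone stage by the chelated tetrahedral intermediate), giving the 3,5-diketo ester without epimerising the α-methyl centre.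

Step 12
Reactants: 18 tert-butyl (6S,7R)-7-[(tert-butyldimethylsilyl)oxy]-6-methyl-3,5-dioxooctanoate
Product: 20 tert-butyl 2-[(2R,3S)-2,3-dimethyl-4-oxo-3,4-dihydro-2H-pyran-6-yl]acetate, via hydroxy diketone 19 (not isolated)
Conditions: HF·pyridine, THF, 0 °C to rt; then PPTS (cat.), toluene, 40 °C
Reagents that add atoms: none
Why: Desilylation frees the hydroxyl, which adds to the C3 ketone in a 6-exo-trig hemiketalisation and dehydrates to the 2,3-dihydro-4H-pyran-4-one (ring A), the syn aldol relationship becoming the cis-2,3-dimethyl pattern and the tert-butyl ester disfavouring the competing 2-pyranone closure.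

Step 13
Reactants: 20 tert-butyl 2-[(2R,3S)-2,3-dimethyl-4-oxo-3,4-dihydro-2H-pyran-6-yl]acetate; 21 (E)-cinnamaldehyde
Product: 22 tert-butyl (3R)-2-[(2R,3S)-2,3-dimethyl-4-oxo-3,4-dihydro-2H-pyran-6-yl]-5-oxo-3-phenylpentanoate (C2 epimers)
Conditions: (S)-α,α-diphenylprolinol trimethylsilyl ether (10 mol%), LiOAc (10 mol%), EtOH, 0 °C to rt
Reagents that add atoms: none
Why: In this iminium-catalysed Michael addition of the doubly activated methylene (ester and vinylogous acyl) to cinnamaldehyde, the silyloxydiphenylmethyl group of the (S)-catalyst shields one face of the E-iminium ion and should set the benzylic centre as (R), while the centre α to the ester forms as a mixture that is planarised in step 16.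

Step 14
Reactants: 22 tert-butyl (3R)-2-[(2R,3S)-2,3-dimethyl-4-oxo-3,4-dihydro-2H-pyran-6-yl]-5-oxo-3-phenylpentanoate
Product: 23 (3R)-5-tert-butoxy-4-[(2R,3S)-2,3-dimethyl-4-oxo-3,4-dihydro-2H-pyran-6-yl]-5-oxo-3-phenylpentanoic acid (C4 epimers)
Conditions: NaClO2, NaH2PO4, 2-methylbut-2-ene, t-BuOH/H2O, 0 °C to rt
Reagents that add atoms: NaClO2 [Na+].[O-]Cl=O
Why: Pinnick oxidation converts the aldehyde to the acid under buffered conditions that leave the enone and the epimerisable ring A centres intact, the alkene scavenger removing HOCl.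

Step 15
Reactants: 23 (3R)-5-tert-butoxy-4-[(2R,3S)-2,3-dimethyl-4-oxo-3,4-dihydro-2H-pyran-6-yl]-5-oxo-3-phenylpentanoic acid
Product: 25 (4R)-3-[(2R,3S)-2,3-dimethyl-4-oxo-3,4-dihydro-2H-pyran-6-yl]-4-phenyloxane-2,6-dione, via diacid 24 (not isolated)
Conditions: TFA, CH2Cl2, 0 °C; evaporation; then DCC, CH2Cl2, 0 °C to rt; filtration
Reagents that add atoms: none
Why: Acidolysis of the tert-butyl ester followed by carbodiimide dehydration closes the six-membered glutaric anhydride, a temporary ring that activates the acyl carbon next to ring A and masks the side-chain acid, and cold, short handling should prevent decarboxylation of the vinylogous β-keto acid.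

Step 16
Reactants: 11 (5S)-3-{[(1R,3S)-2,2-dimethyl-3-(prop-1-en-2-yl)cyclobutyl]methyl}-5-[2-(diphenylphosphoryl)propan-2-yl]oxolan-2-one; 25 (4R)-3-[(2R,3S)-2,3-dimethyl-4-oxo-3,4-dihydro-2H-pyran-6-yl]-4-phenyloxane-2,6-dione
Product: 29 (3S)-3-[(2R,3S,6R)-6-{[(1R,3S)-2,2-dimethyl-3-(prop-1-en-2-yl)cyclobutyl]methyl}-4-hydroxy-2,3-dimethyl-6-(3-methylbut-2-en-1-yl)-5,7-dioxo-3,5,6,7-tetrahydro-2H-chromen-8-yl]-3-phenylpropanoic acid, via ketene acid 26 (not isolated), via acyl lactone 27 (not isolated), via hydroxy phosphine oxide 28 (not isolated)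
Conditions: 25, LiN(SiMe3)2 (1.0 equiv), THF, −78 °C, cannulated into 11 + LiN(SiMe3)2 (1.05 equiv), THF, −78 to 0 °C; then KOtBu (3 equiv), 0 to 35 °C; cold aq. HCl to pH 4
Reagents that add atoms: none
Why: Proposed new method: deprotonation of anhydride 25 at its doubly activated C3–H gives an enolate that opens by E1cB to vinylketene carboxylate 26, whose sp carbonyl carbon (future C7) C-acylates the lithium enolate of 11 at lactone C3 (future C6) to give 27 as a vinylogous β-diketone dienolate; the γ-carbon of this dienolate (future C4a) then attacks the lactone carbonyl (future C5) in a 6-(enolexo)-exo-trig Claisen closure of ring B, the lactone C–O bond breaks, and with KOtBu the freed β-phosphoryl alkoxide of 28 undergoes syn Horner–Wittig elimination to the prenyl group. The closest known reaction types are base-induced ketene formation from activated acyl derivatives, C-acylation of ester and lactone enolates by ketenes, anionic annulations in which a lactone carbonyl is the acyl donor (Hauser–Kraus phthalide annulation) and Horner–Wittig olefination. The only new stereocentre, quaternary C6, is set in the first C–C bond formation: the ketene adds to the planar lactone enolate anti to the very bulky CMe2P(O)Ph2 group at lactone C5 (the established 1,3-induction in α-functionalisation of γ-substituted butyrolactone enolates), and because the ring fixes the enolate geometry the two similar CH2 substituents on C6 never have to be told apart; the controlling lactone centre is then erased as the prenyl alkene carbon. The step needs C- rather than O-acylation and attack at the ketene rather than at the remaining anhydride carbonyl, which the small, strongly electrophilic sp carbon and the reversibility of O-acylation should secure, and it needs closure at C4a only, which is enforced because closure through the α-carbon or through oxygen would give a four-membered ring. The driving force is formation of the enolised β-triketone anion and the irreversible loss of Ph2P(O)OK.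

## Compound list

1 | (1S,5S)-4,6,6-trimethylbicyclo[3.1.1]hept-3-en-2-one [(−)-verbenone] | CC1=CC(=O)[C@H]2C[C@@H]1C2(C)C | starting material
2 | (1S,3R)-3-acetyl-2,2-dimethylcyclobutane-1-carboxylic acid | CC(=O)[C@@H]1C[C@H](C(=O)O)C1(C)C | intermediate
3 | (1S,3S)-2,2-dimethyl-3-(prop-1-en-2-yl)cyclobutane-1-carboxylic acid | C=C(C)[C@@H]1C[C@H](C(=O)O)C1(C)C | intermediate
4 | [(1S,3S)-2,2-dimethyl-3-(prop-1-en-2-yl)cyclobutyl]methanol | C=C(C)[C@@H]1C[C@H](CO)C1(C)C | intermediate
5 | [(1S,3S)-2,2-dimethyl-3-(prop-1-en-2-yl)cyclobutyl]methyl trifluoromethanesulfonate | C=C(C)[C@@H]1C[C@H](COS(=O)(=O)C(F)(F)F)C1(C)C | intermediate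
6 | diphenyl(propan-2-yl)phosphane oxide | CC(C)P(=O)(c1ccccc1)c1ccccc1 | starting material
7 | methyl 4-chloro-4-oxobutanoate | COC(=O)CCC(=O)Cl | starting material
8 | methyl 5-(diphenylphosphoryl)-5-methyl-4-oxohexanoate | COC(=O)CCC(=O)C(C)(C)P(=O)(c1ccccc1)c1ccccc1 | intermediate
9 | methyl (4S)-5-(diphenylphosphoryl)-4-hydroxy-5-methylhexanoate | COC(=O)CC[C@H](O)C(C)(C)P(=O)(c1ccccc1)c1ccccc1 | intermediate
10 | (5S)-5-[2-(diphenylphosphoryl)propan-2-yl]oxolan-2-one | O=C1CC[C@H](O1)C(C)(C)P(=O)(c1ccccc1)c1ccccc1 | intermediate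
11 | (5S)-3-{[(1R,3S)-2,2-dimethyl-3-(prop-1-en-2-yl)cyclobutyl]methyl}-5-[2-(diphenylphosphoryl)propan-2-yl]oxolan-2-one (C3 epimers) | C=C(C)[C@@H]1C[C@H](CC2C[C@H](OC2=O)C(C)(C)P(=O)(c2ccccc2)c2ccccc2)C1(C)C | intermediate
12 | (4S)-4-benzyl-3-propanoyl-1,3-oxazolidin-2-one | CCC(=O)N1[C@@H](Cc2ccccc2)COC1=O | starting material
13 | acetaldehyde | CC=O | starting material
14 | (4S)-4-benzyl-3-[(2S,3R)-3-hydroxy-2-methylbutanoyl]-1,3-oxazolidin-2-one | O=C(N1[C@@H](Cc2ccccc2)COC1=O)[C@@H](C)[C@@H](C)O | intermediate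
15 | (2S,3R)-3-hydroxy-N-methoxy-N,2-dimethylbutanamide | CON(C)C(=O)[C@@H](C)[C@@H](C)O | intermediate
16 | (2S,3R)-3-[(tert-butyldimethylsilyl)oxy]-N-methoxy-N,2-dimethylbutanamide | CON(C)C(=O)[C@@H](C)[C@@H](C)O[Si](C)(C)C(C)(C)C | intermediate
17 | tert-butyl 3-oxobutanoate | CC(=O)CC(=O)OC(C)(C)C | starting material
18 | tert-butyl (6S,7R)-7-[(tert-butyldimethylsilyl)oxy]-6-methyl-3,5-dioxooctanoate | CC(C)(C)OC(=O)CC(=O)CC(=O)[C@@H](C)[C@@H](C)O[Si](C)(C)C(C)(C)C | intermediate
19 | tert-butyl (6S,7R)-7-hydroxy-6-methyl-3,5-dioxooctanoate | CC(C)(C)OC(=O)CC(=O)CC(=O)[C@@H](C)[C@@H](C)O | intermediate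
20 | tert-butyl 2-[(2R,3S)-2,3-dimethyl-4-oxo-3,4-dihydro-2H-pyran-6-yl]acetate | CC(C)(C)OC(=O)CC1=CC(=O)[C@@H](C)[C@@H](C)O1 | intermediate
21 | (E)-cinnamaldehyde | O=C/C=C/c1ccccc1 | starting material
22 | tert-butyl (3R)-2-[(2R,3S)-2,3-dimethyl-4-oxo-3,4-dihydro-2H-pyran-6-yl]-5-oxo-3-phenylpentanoate (C2 epimers) | CC(C)(C)OC(=O)C([C@@H](CC=O)c1ccccc1)C1=CC(=O)[C@@H](C)[C@@H](C)O1 | intermediate
23 | (3R)-5-tert-butoxy-4-[(2R,3S)-2,3-dimethyl-4-oxo-3,4-dihydro-2H-pyran-6-yl]-5-oxo-3-phenylpentanoic acid (C4 epimers) | CC(C)(C)OC(=O)C([C@@H](CC(=O)O)c1ccccc1)C1=CC(=O)[C@@H](C)[C@@H](C)O1 | intermediate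
24 | (3R)-2-[(2R,3S)-2,3-dimethyl-4-oxo-3,4-dihydro-2H-pyran-6-yl]-3-phenylpentanedioic acid (C2 epimers) | OC(=O)C([C@@H](CC(=O)O)c1ccccc1)C1=CC(=O)[C@@H](C)[C@@H](C)O1 | intermediate
25 | (4R)-3-[(2R,3S)-2,3-dimethyl-4-oxo-3,4-dihydro-2H-pyran-6-yl]-4-phenyloxane-2,6-dione (C3 epimers) | O=C1OC(=O)C[C@@H](c2ccccc2)C1C3=CC(=O)[C@@H](C)[C@@H](C)O3 | intermediate
26 | (3S)-4-[(2R,3S)-2,3-dimethyl-4-oxo-3,4-dihydro-2H-pyran-6-yl]-5-oxo-3-phenylpent-4-enoic acid (vinylketene, present as its lithium carboxylate) | O=C=C([C@@H](CC(=O)O)c1ccccc1)C1=CC(=O)[C@@H](C)[C@@H](C)O1 | intermediate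
27 | (3R)-5-[(3S,5S)-3-{[(1R,3S)-2,2-dimethyl-3-(prop-1-en-2-yl)cyclobutyl]methyl}-5-[2-(diphenylphosphoryl)propan-2-yl]-2-oxooxolan-3-yl]-4-[(2R,3S)-2,3-dimethyl-4-oxo-3,4-dihydro-2H-pyran-6-yl]-5-oxo-3-phenylpentanoic acid (C4 epimers, present as dianion) | C=C(C)[C@@H]1C[C@H](C[C@]2(C[C@H](OC2=O)C(C)(C)P(=O)(c3ccccc3)c3ccccc3)C(=O)C([C@@H](CC(=O)O)c3ccccc3)C3=CC(=O)[C@@H](C)[C@@H](C)O3)C1(C)C | intermediate
28 | (3S)-3-[(2R,3S,6S)-6-{[(1R,3S)-2,2-dimethyl-3-(prop-1-en-2-yl)cyclobutyl]methyl}-6-[(2S)-3-(diphenylphosphoryl)-2-hydroxy-3-methylbutyl]-4-hydroxy-2,3-dimethyl-5,7-dioxo-3,5,6,7-tetrahydro-2H-chromen-8-yl]-3-phenylpropanoic acid | C=C(C)[C@@H]1C[C@H](C[C@@]2(C[C@H](O)C(C)(C)P(=O)(c3ccccc3)c3ccccc3)C(=O)C3=C(O)[C@@H](C)[C@@H](C)OC3=C([C@@H](CC(=O)O)c3ccccc3)C2=O)C1(C)C | intermediate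
29 | (3S)-3-[(2R,3S,6R)-6-{[(1R,3S)-2,2-dimethyl-3-(prop-1-en-2-yl)cyclobutyl]methyl}-4-hydroxy-2,3-dimethyl-6-(3-methylbut-2-en-1-yl)-5,7-dioxo-3,5,6,7-tetrahydro-2H-chromen-8-yl]-3-phenylpropanoic acid (CNP0328119.1) | C=C(C)[C@@H]1C[C@H](C[C@@]2(CC=C(C)C)C(=O)C3=C(O)[C@@H](C)[C@@H](C)OC3=C([C@@H](CC(=O)O)c3ccccc3)C2=O)C1(C)C | target

## Step count and risks

Total step count: 16. Longest linear sequence: 9 steps (steps 8 to 16).

Steps most likely to fail:

1. Step 16 (proposed new method). The lactone enolate may be acylated on oxygen, it may attack the intact anhydride carbonyl instead of the ketene, or the E1cB opening may be slower than decay of the enolate. The fallback sets out from 25 and 11, returns at 29, separates the two C–C bond formations and uses known reaction types only. Methanolysis of 25 at the less hindered carbonyl should give hemi-ester acid F1. 1-Chloro-N,N,2-trimethylprop-1-en-1-amine converts it into acid chloride F2. Lactone 11 is silylated (LiN(iPr)2, Me3SiCl) to silyl ketene acetal F3. C-Acylation of F3 by F2 (Mukaiyama-type acylation of a ketene silyl acetal, ZnCl2 if needed, again anti to the lactone C5 substituent) should give acyl lactone methyl ester F4, which is isolated. KOtBu then effects the Claisen closure onto the lactone carbonyl and the Horner–Wittig elimination to target methyl ester F5, and Me3SnOH hydrolysis gives 29.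

2. Step 7. The SN2 displacement at the β-branched carbon may be slower than decomposition of the lactone enolate, or the triflate may ionise with ring expansion. The fallback sets out from 4 and 10 and returns at 11. Oxidation of 4 with 1,1,1-triacetoxy-1,1-dihydro-1,2-benziodoxol-3(1H)-one gives aldehyde F6. Aldol addition of the lithium enolate of 10 gives hydroxy lactone F7. Mesylation gives mesylate F8, and DBU elimination gives alkylidene lactone F9. Conjugate reduction with [(Ph3P)CuH]6, which leaves the isolated isopropenyl group alone, then gives 11.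

3. Step 13. The methylene of 20 may be too weakly acidic for turnover under iminium catalysis, or face selection may be poor. The fallback sets out from 20 and returns at 23. Asymmetric allylic alkylation of the sodium enolate of 20 with cinnamyl methyl carbonate ([Ir(cod)Cl]2, chiral binaphthol-derived phosphoramidite ligand of the enantiomer that gives the (R) centre) should give branched alkene F10. 9-BBN hydroboration with NaBO3 oxidation gives primary alcohol F11, and TEMPO/PhI(OAc)2 in wet MeCN oxidises it to 23.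

Further compounds
F1 | step 16 | (3R)-2-[(2R,3S)-2,3-dimethyl-4-oxo-3,4-dihydro-2H-pyran-6-yl]-5-methoxy-5-oxo-3-phenylpentanoic acid (C2 epimers) | COC(=O)C[C@@H](c1ccccc1)C(C(=O)O)C1=CC(=O)[C@@H](C)[C@@H](C)O1
F2 | step 16 | methyl (3R)-5-chloro-4-[(2R,3S)-2,3-dimethyl-4-oxo-3,4-dihydro-2H-pyran-6-yl]-5-oxo-3-phenylpentanoate (C4 epimers) | COC(=O)C[C@@H](c1ccccc1)C(C(=O)Cl)C1=CC(=O)[C@@H](C)[C@@H](C)O1
F3 | step 16 | {[(5S)-3-{[(1R,3S)-2,2-dimethyl-3-(prop-1-en-2-yl)cyclobutyl]methyl}-5-[2-(diphenylphosphoryl)propan-2-yl]-4,5-dihydrofuran-2-yl]oxy}trimethylsilane | C=C(C)[C@@H]1C[C@H](CC2=C(O[Si](C)(C)C)O[C@@H](C2)C(C)(C)P(=O)(c2ccccc2)c2ccccc2)C1(C)C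
F4 | step 16 | methyl ester of 27 (acyl lactone methyl ester, C4 epimers) | C=C(C)[C@@H]1C[C@H](C[C@]2(C[C@H](OC2=O)C(C)(C)P(=O)(c3ccccc3)c3ccccc3)C(=O)C([C@@H](CC(=O)OC)c3ccccc3)C3=CC(=O)[C@@H](C)[C@@H](C)O3)C1(C)C
F5 | step 16 | methyl ester of 29 (target methyl ester) | C=C(C)[C@@H]1C[C@H](C[C@@]2(CC=C(C)C)C(=O)C3=C(O)[C@@H](C)[C@@H](C)OC3=C([C@@H](CC(=O)OC)c3ccccc3)C2=O)C1(C)C
F6 | step 7 | (1S,3S)-2,2-dimethyl-3-(prop-1-en-2-yl)cyclobutane-1-carbaldehyde | C=C(C)[C@@H]1C[C@H](C=O)C1(C)C
F7 | step 7 | (5S)-3-{[(1S,3S)-2,2-dimethyl-3-(prop-1-en-2-yl)cyclobutyl](hydroxy)methyl}-5-[2-(diphenylphosphoryl)propan-2-yl]oxolan-2-one (epimers at C3 and the carbinol) | C=C(C)[C@@H]1C[C@H](C(O)C2C[C@H](OC2=O)C(C)(C)P(=O)(c2ccccc2)c2ccccc2)C1(C)C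
F8 | step 7 | methanesulfonate of F7 | C=C(C)[C@@H]1C[C@H](C(OS(C)(=O)=O)C2C[C@H](OC2=O)C(C)(C)P(=O)(c2ccccc2)c2ccccc2)C1(C)C
F9 | step 7 | (3E,5S)-3-{[(1R,3S)-2,2-dimethyl-3-(prop-1-en-2-yl)cyclobutyl]methylidene}-5-[2-(diphenylphosphoryl)propan-2-yl]oxolan-2-one | C=C(C)[C@@H]1C[C@H](/C=C2\C[C@H](OC2=O)C(C)(C)P(=O)(c2ccccc2)c2ccccc2)C1(C)C
F10 | step 13 | tert-butyl (3R)-2-[(2R,3S)-2,3-dimethyl-4-oxo-3,4-dihydro-2H-pyran-6-yl]-3-phenylpent-4-enoate (C2 epimers) | CC(C)(C)OC(=O)C([C@@H](C=C)c1ccccc1)C1=CC(=O)[C@@H](C)[C@@H](C)O1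
F11 | step 13 | tert-butyl (3R)-2-[(2R,3S)-2,3-dimethyl-4-oxo-3,4-dihydro-2H-pyran-6-yl]-5-hydroxy-3-phenylpentanoate (C2 epimers) | CC(C)(C)OC(=O)C([C@@H](CCO)c1ccccc1)C1=CC(=O)[C@@H](C)[C@@H](C)O1
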